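**Remark on the chemistry:** the target is achiral. Indole numbering (N1, C2, C3, C3a, C4–C7, C7a) is used throughout; ring A is the benzene ring and ring B the pyrrole ring.

## Analysis of the target

2,3,4,7-Tetrabromo-1H-indole (16) is a planar bicycle in which benzene ring A (C3a, C4–C7, C7a) is fused to pyrrole ring B (N1, C2, C3, C3a, C7a). It has no stereocentre, so the whole problem is one of regiochemistry: two bromines sit on ring A at C4 and C7, next to the ring fusion and para to each other, and two sit on ring B at C2 and C3. Electrophilic bromination of an indole goes to C3, then C2, then C5 or C6, so the C4 and C7 bromines cannot be put on a finished indole and must come with the starting arene. The 2,3-dibromo-1H-pyrrole part is the sensitive region, because it is electron-rich, has a free N–H, and its C2–Br bond is readily lost by hydrolysis or over-oxidation. The four C–Br bonds also exclude late cross-coupling, halogen–metal exchange and hydrogenation, and the C3 bromine is peri to the C4 bromine, so the last substitution at C3 is crowded. The strategy rests on one feature: C3 carries only a bromine in place of hydrogen and is bonded to C3a, while C2 lies between C3 and N1, so a formyl carbon on C3a and a glycinate α-carbon on N1 are placed to form the C2–C3 bond by aldol condensation. The ester that this leaves on C2 marks that carbon for exchange against bromine.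

## Retrosynthetic reasoning

**16 back to 14 (C2–Br and C3–Br).** Both ring B bromines are removed first, because the 2,3-dibromopyrrole unit is the least robust part and should be made last. C3 is disconnected to a C–H and C2 to a carboxylic acid, giving 4,7-dibromo-1H-indole-2-carboxylic acid (14). The forward reaction has to brominate C3 and replace the carboxyl group at C2 by ipso attack with decarboxylation, passing through the tribromo acid 15. Cutting here turns the carboxyl group left by the ring synthesis into the handle for the fourth bromine.

**14 back to 12 (N–S and ester C–O).** The acid is traced to the N-sulfonyl methyl ester 12. One basic hydrolysis removes both groups, by way of the N–H ester 13. The sulfonyl group is needed only while the ring is being built.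

**12 back to 10 (C2–C3, the key disconnection).** Ring B is opened between C2 and C3 to give the N-aryl-N-sulfonyl glycinate 10, with the formyl group on the future C3a and the glycinate carbon on N1. This cut is chosen over N1–C2 or C3–C3a because it uses the one pyrrole carbon (C3) that can come from an aldehyde. Both partners then hang on adjacent ring A carbons that already carry the correct bromines. The forward step must add the enolate to the aldehyde, through the hydroxyindoline 11, and then dehydrate.

**10 back to 8 and 9 (N–CH2).** The glycinate arm is detached as methyl bromoacetate (9), leaving the secondary sulfonamide 8. The sulfonyl group makes the N–H acidic enough for mild alkylation, and later acidifies the glycinate CH2.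

**8 back to 6 and 7 (N–S).** The sulfonamide is cut to the amino aldehyde 6 and p-toluenesulfonyl chloride (7).

**6 back to 4 and 3 (C7a–N).** The amine is traced through the aryl azide 4 to the aryl fluoride 3. The nitrogen is introduced at the azide oxidation level because a free amine nucleophile would condense with the aldehyde. The fluoride is ortho to the formyl group and is the best leaving group on the ring, so substitution should occur only there.

**3 back to 1 (C3a–CHO).** The formyl group is removed to give 1,4-dibromo-2-fluorobenzene (1). Its only C–H flanked by two halogens lies between fluorine and bromine, so deprotonation there, by way of the aryllithium 2, and formylation place the carbon exactly where C3 has to be attached. Compound 1 already carries the two para bromines that become C4–Br and C7–Br.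

## Alternatives that were turned down

Alternative 1: ring A built by cycloaddition of a thiophene dioxide.
- Disconnection: C3a–C4 and C7–C7a, cutting ring A into a four-carbon dibromodiene and the alkene of a five-membered enecarbamate.
- Forward key step: the diene 2,5-dibromothiophene 1,1-dioxide A1 adds across the C=C of the enecarbamate tert-butyl 2,3-dihydro-1H-pyrrole-1-carboxylate A2. The sulfonyl bridge is then extruded to give the cis-fused tetrahydroindole A3, tert-butyl cis-4,7-dibromo-2,3,3a,7a-tetrahydro-1H-indole-1-carboxylate.
- For it: the symmetry of A1 fixes the bromines at C4 and C7 with no regiochemical question. The electron-poor diene A1 and the electron-rich alkene A2 are well matched. The bicyclic skeleton is reached in very few steps, and on this count it beats the chosen route.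
- Against it: A3 is two oxidation levels below an indole. Aromatising ring A means removing the two ring-fusion hydrogens next to vinylic C–Br bonds, and dehydrobromination is the easier way for such a diene to become aromatic, which would lose a bromine. A1 also tends to dimerise, and A3 is itself a diene that can react again with A1. Carbamate removal, a second dehydrogenation and a double bromination would still follow.
- Comparison: the chosen route keeps ring A aromatic from 1 onward and reaches the indole oxidation level directly in the ring-forming step. It gives up brevity for security of the C4 and C7 bromines.

Alternative 2: both rings from a [2+2+2] cyclotrimerisation.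
- Disconnection: C3a–C7a, C4–C5 and C6–C7, reducing the bicycle to an acyclic ynamide diyne and a two-carbon alkyne.
- Forward key step: the bis-silylated ynamide diyne A4 and acetylene A5 are joined by RhCl(PPh3)3 or CpCo(CO)2 in one cyclotrimerisation to give the bis-silyl indoline A6, 1-tosyl-4,7-bis(trimethylsilyl)indoline.
- For it: three C–C bonds and two rings form in one step, which the chosen route cannot match. A5 is symmetric and the tether of A4 fixes the orientation.
- Against it: the bromines are only represented by silicon. Ipso-bromodesilylation at C7 is helped by the ortho nitrogen. C4 is meta to nitrogen, and the free C5 position para to nitrogen competes for the electrophile. Two bulky silyl termini slow the cyclotrimerisation, and A4 needs an ynamide coupling of its own. After A6 there remain two desilylations, oxidation of the indoline, sulfonamide cleavage and the double bromination of ring B.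
- Comparison: the sequence is longer and its regiochemistry is less certain. The chosen route carries real C–Br bonds at C4 and C7 from the first compound.

Alternative 3: symmetric aryne annulated by a dehydroalanine ester.
- Disconnection: N1–C7a and C3–C3a, joining a two-carbon aryne unit to an N–C–C fragment.
- Forward key step: CsF in MeCN converts the silyl triflate A7 into the aryne 3,6-dibromobenzyne A8. The carbamate nitrogen of methyl 2-[(tert-butoxycarbonyl)amino]acrylate A9 adds to A8, and the resulting aryl anion closes onto the acrylate terminus to give the indoline diester A10, 1-tert-butyl 2-methyl 4,7-dibromoindoline-1,2-dicarboxylate.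
- For it: it is the most convergent of the four plans. A8 is symmetric, so there is no regiochemical issue in the addition of A9. A10 carries the same C2 carboxyl handle, so the endgame would resemble that of the chosen route.
- Against it: after N-addition the aryl anion sits on the future C3a, directly next to the C4 bromine. Loss of bromide to give a second aryne competes with a ring closure that is formally 5-endo-trig. A7 is not a catalogue compound; its preparation takes several steps and meets the same risk of halogen–metal exchange when the silyl group is installed. A10 is an indoline and still has to be dehydrogenated and deprotected.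
- Comparison: the chosen route closes ring B 5-exo from an ester enolate, not from an aryl anion flanked by bromine. It starts from a cheap arene and needs no oxidation step. It pays for this with a linear sequence.

Key step: step 6

**Remark:** equivalents and temperatures are proposed starting values. Compound 11 is expected as a mixture of diastereomers; this has no consequence because both stereocentres disappear on dehydration.

## Route

Step 1
Reactants: 1 1,4-dibromo-2-fluorobenzene
Product: 3 3,6-dibromo-2-fluorobenzaldehyde, via (3,6-dibromo-2-fluorophenyl)lithium 2 (not isolated)
Conditions: LiN(iPr)2 (LDA, 1.1 equiv), THF, −78 °C; DMF (1.5 equiv), −78 °C; then 1 M HCl, −78 °C → rt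
Reagents that add atoms: N,N-dimethylformamide, CN(C)C=O
Why: Directed ortho-metalation followed by formylation of the aryllithium; the C–H between fluorine and bromine is the most acidic on the ring, the amide base deprotonates without bromine–lithium exchange, and trapping at −78 °C should outrun loss of lithium halide from 2.

Step 2
Reactants: 3 3,6-dibromo-2-fluorobenzaldehyde
Product: 4 2-azido-3,6-dibromobenzaldehyde
Conditions: NaN3 (1.2 equiv), DMSO, rt → 40 °C (solution not concentrated to dryness)
Reagents that add atoms: sodium azide, [Na+].[N-]=[N+]=[N-]
Why: Nucleophilic aromatic substitution of a fluoride ortho to a formyl group; addition is rate-limiting, so fluoride should be displaced far faster than the C6 bromide that is also ortho to the aldehyde, and azide cannot condense with the carbonyl group.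

Step 3
Reactants: 4 2-azido-3,6-dibromobenzaldehyde
Product: 6 2-amino-3,6-dibromobenzaldehyde, via 3,6-dibromo-2-[(trimethylphosphoranylidene)amino]benzaldehyde 5 (not isolated)
Conditions: PMe3 (1.2 equiv, 1 M in THF), THF, 0 °C → rt; then H2O, rt → 40 °C
Reagents that add atoms: none
Why: Staudinger reduction; the phosphine attacks only the azide, so the aldehyde and both aryl bromides should survive, and the trimethylphosphine aza-ylide 5 is chosen because it hydrolyses readily even on a hindered, electron-poor aryl nitrogen.

Step 4
Reactants: 6 2-amino-3,6-dibromobenzaldehyde; 7 p-toluenesulfonyl chloride
Product: 8 N-(3,6-dibromo-2-formylphenyl)-4-methylbenzenesulfonamide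
Conditions: 7 (1.3 equiv), pyridine, DMAP (cat.), 60 °C
Reagents that add atoms: none
Why: Sulfonylation of an aniline; heating with an acyl-transfer catalyst is proposed because the nitrogen is flanked by bromine and a hydrogen-bonded formyl group, and the same crowding should stop the reaction after one sulfonyl group.

Step 5
Reactants: 8 N-(3,6-dibromo-2-formylphenyl)-4-methylbenzenesulfonamide; 9 methyl bromoacetate
Product: 10 methyl N-(3,6-dibromo-2-formylphenyl)-N-tosylglycinate
Conditions: 9 (1.2 equiv), K2CO3 (1.5 equiv), DMF, 0 °C → rt, stopped when 8 is consumed
Reagents that add atoms: none
Why: SN2 N-alkylation of an acidic aryl sulfonamide with a reactive α-halo ester; carbonate at or below room temperature should deprotonate N–H but only slowly enolise the product, and any material that cyclises early joins the route again in step 6.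

Step 6
Reactants: 10 methyl N-(3,6-dibromo-2-formylphenyl)-N-tosylglycinate
Product: 12 methyl 4,7-dibromo-1-tosyl-1H-indole-2-carboxylate, via methyl 4,7-dibromo-3-hydroxy-1-tosylindoline-2-carboxylate 11 (not isolated)
Conditions: DBU (1.5 equiv), MeCN, rt → 60 °C
Reagents that add atoms: none
Why: The amidine base removes a proton from the glycinate CH2, which is acidified by the ester and the N-sulfonyl group, and the enolate carbon adds to the ortho formyl carbon to give the hydroxyindoline 11. A second deprotonation at C2 and E1cB loss of hydroxide from C3 then give the aromatic pyrrole ring. The closest known reaction type is the aldol cyclisation and dehydration, under basic conditions, of glycine esters that carry both an N-sulfonyl and an N-(2-acylaryl) group, which gives indole-2-carboxylic esters. Ring B closes by forming the C2–C3 bond in a 5-exo-trig mode, the enolate carbon attacking a carbonyl group that lies outside the new ring. The two stereocentres of 11 are formed without control and both are erased on aromatisation, so no stereocentre remains. The selectivity required is chemoselectivity alone, and the substrate supplies it because its only acidic C–H unit is the glycinate CH2 and the only carbonyl electrophile that this carbon can reach is the formyl group. The competing loss of p-toluenesulfinate from the enolate is opposed by the gain of aromaticity on loss of hydroxide. The non-nucleophilic base should leave both C–Br bonds and the N–S bond alone.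

Step 7
Reactants: 12 methyl 4,7-dibromo-1-tosyl-1H-indole-2-carboxylate
Product: 14 4,7-dibromo-1H-indole-2-carboxylic acid, via methyl 4,7-dibromo-1H-indole-2-carboxylate 13 (not isolated)
Conditions: KOH (6 equiv), MeOH/THF/H2O, 65 °C; then 1 M HCl to pH 2
Reagents that add atoms: potassium hydroxide, [K+].[OH-]
Why: Basic hydrolysis; hydroxide attacks sulfur and expels the ester-stabilised indolide, which is expected to happen first, and then saponifies the ester, while the unactivated aryl bromides should be inert to substitution.

Step 8
Reactants: 14 4,7-dibromo-1H-indole-2-carboxylic acid
Product: 16 2,3,4,7-tetrabromo-1H-indole, via 3,4,7-tribromo-1H-indole-2-carboxylic acid 15 (not isolated)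
Conditions: NBS (2.1 equiv), DMF, 0 °C → rt, dark
Reagents that add atoms: N-bromosuccinimide, O=C1CCC(=O)N1Br
Why: Electrophilic bromination at C3 followed by Hunsdiecker-type ipso-bromodecarboxylation of an electron-rich heteroaryl carboxylic acid; the second bromonium equivalent attacks the C2–C3 enamine unit and the σ-complex rearomatises by losing the carboxyl group in place of a proton, while ring A, deactivated by two bromines, should stay untouched.

## Compound list

1 | 1,4-dibromo-2-fluorobenzene | Fc1cc(Br)ccc1Br | starting material
2 | (3,6-dibromo-2-fluorophenyl)lithium | [Li]c1c(F)c(Br)ccc1Br | intermediate
3 | 3,6-dibromo-2-fluorobenzaldehyde | O=Cc1c(F)c(Br)ccc1Br | intermediate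
4 | 2-azido-3,6-dibromobenzaldehyde | [N-]=[N+]=Nc1c(Br)ccc(Br)c1C=O | intermediate
5 | 3,6-dibromo-2-[(trimethylphosphoranylidene)amino]benzaldehyde | CP(C)(C)=Nc1c(Br)ccc(Br)c1C=O | intermediate
6 | 2-amino-3,6-dibromobenzaldehyde | Nc1c(Br)ccc(Br)c1C=O | intermediate
7 | p-toluenesulfonyl chloride | Cc1ccc(S(=O)(=O)Cl)cc1 | starting material
8 | N-(3,6-dibromo-2-formylphenyl)-4-methylbenzenesulfonamide | Cc1ccc(S(=O)(=O)Nc2c(Br)ccc(Br)c2C=O)cc1 | intermediate
9 | methyl bromoacetate | COC(=O)CBr | starting material
10 | methyl N-(3,6-dibromo-2-formylphenyl)-N-tosylglycinate | COC(=O)CN(c1c(Br)ccc(Br)c1C=O)S(=O)(=O)c1ccc(C)cc1 | intermediate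
11 | methyl 4,7-dibromo-3-hydroxy-1-tosylindoline-2-carboxylate (mixture of diastereomers, racemic) | COC(=O)C1C(O)c2c(Br)ccc(Br)c2N1S(=O)(=O)c1ccc(C)cc1 | intermediate
12 | methyl 4,7-dibromo-1-tosyl-1H-indole-2-carboxylate | COC(=O)c1cc2c(Br)ccc(Br)c2n1S(=O)(=O)c1ccc(C)cc1 | intermediate
13 | methyl 4,7-dibromo-1H-indole-2-carboxylate | COC(=O)c1cc2c(Br)ccc(Br)c2[nH]1 | intermediate
14 | 4,7-dibromo-1H-indole-2-carboxylic acid | OC(=O)c1cc2c(Br)ccc(Br)c2[nH]1 | intermediate
15 | 3,4,7-tribromo-1H-indole-2-carboxylic acid | OC(=O)c1[nH]c2c(Br)ccc(Br)c2c1Br | intermediate
16 | 2,3,4,7-tetrabromo-1H-indole | Brc1[nH]c2c(Br)ccc(Br)c2c1Br | target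

## Step count and least certain steps

Total step count: 8. Longest linear sequence: 8 steps (1 to 16).

**Step 6 (key step).** The cyclisation may stop at the aldol stage. Alternatively, the enolate may expel p-toluenesulfinate, a far better leaving group than hydroxide, either before ring closure or from 11; that would remove the activating group and leave oxygen on C3. The fallback separates the two events and makes the oxygen the better leaving group. It sets out from 10: K2CO3 in MeOH/THF at 0 °C should stop at the hydroxy ester 11, which is isolated. MsCl and Et3N in CH2Cl2 at 0 °C convert it into methyl 4,7-dibromo-3-[(methylsulfonyl)oxy]-1-tosylindoline-2-carboxylate F1. DBU at 0 °C → rt then eliminates methanesulfonate, and the sequence returns to the route at 12.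

**Step 8.** The ipso substitution at the carboxyl-bearing C2 may be slow on a ring that already carries three bromines, so that the reaction stops at 15. Forcing it with more brominating agent invites over-oxidation of ring B or hydrolysis at C2. The fallback removes the carboxyl group before any bromine enters ring B. It sets out from 14: protodecarboxylation with Ag2CO3 (10 mol %) and AcOH in DMSO at 120 °C should give 4,7-dibromo-1H-indole F2. NBS (2.05 equiv) in THF at −78 °C → rt then brominates C3 and C2 in turn, and the sequence returns at 16.

**Step 4.** Sulfonylation may be sluggish because the nitrogen lone pair is tied up by the ortho formyl group and shielded by the ortho bromine. Harsher conditions risk double sulfonylation or attack on the aldehyde. The fallback forms the aryl–nitrogen bond in place of the nitrogen–sulfur bond. It sets out from 3: p-toluenesulfonamide and K2CO3 in DMSO at 90 °C should displace the fluoride by nucleophilic aromatic substitution, a known reaction of sulfonamide anions with ortho-fluoro aryl aldehydes and nitriles. It returns at 8 and bypasses steps 2 to 4.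

**Step 5.** Alkylation at a nitrogen with two ortho substituents may be slow, and long exposure to base can start the aldol closure early or trigger elimination of sulfinate from the product. Mixtures of 10, 11 and 12 converge in step 6; the elimination does not. The fallback avoids base altogether. It sets out from 8: a Mitsunobu reaction with methyl glycolate, PPh3 and diisopropyl azodicarboxylate in THF at 0 °C → rt alkylates the acidic sulfonamide under neutral conditions and returns at 10.

## Further compounds

F1 | step 6 | methyl 4,7-dibromo-3-[(methylsulfonyl)oxy]-1-tosylindoline-2-carboxylate | COC(=O)C1C(OS(C)(=O)=O)c2c(Br)ccc(Br)c2N1S(=O)(=O)c1ccc(C)cc1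
F2 | step 8 | 4,7-dibromo-1H-indole | Brc1ccc(Br)c2[nH]ccc12
F0 | step 4 | none | none
F0 | step 5 | none | none
A1 | alternative 1 | 2,5-dibromothiophene 1,1-dioxide | O=S1(=O)C(Br)=CC=C1Br
A2 | alternative 1 | tert-butyl 2,3-dihydro-1H-pyrrole-1-carboxylate | CC(C)(C)OC(=O)N1CCC=C1
A3 | alternative 1 | tert-butyl cis-4,7-dibromo-2,3,3a,7a-tetrahydro-1H-indole-1-carboxylate (racemic) | CC(C)(C)OC(=O)N1CC[C@H]2C(Br)=CC=C(Br)[C@@H]12
A4 | alternative 2 | 4-methyl-N-[4-(trimethylsilyl)but-3-yn-1-yl]-N-[(trimethylsilyl)ethynyl]benzenesulfonamide | Cc1ccc(S(=O)(=O)N(CCC#C[Si](C)(C)C)C#C[Si](C)(C)C)cc1
A5 | alternative 2 | acetylene | C#C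
A6 | alternative 2 | 1-tosyl-4,7-bis(trimethylsilyl)indoline | Cc1ccc(S(=O)(=O)N2CCc3c([Si](C)(C)C)ccc([Si](C)(C)C)c32)cc1
A7 | alternative 3 | 3,6-dibromo-2-(trimethylsilyl)phenyl trifluoromethanesulfonate | C[Si](C)(C)c1c(Br)ccc(Br)c1OS(=O)(=O)C(F)(F)F
A8 | alternative 3 | 3,6-dibromobenzyne | BrC1=CC=C(Br)C#C1
A9 | alternative 3 | methyl 2-[(tert-butoxycarbonyl)amino]acrylate | C=C(NC(=O)OC(C)(C)C)C(=O)OC
A10 | alternative 3 | 1-tert-butyl 2-methyl 4,7-dibromoindoline-1,2-dicarboxylate (racemic) | COC(=O)C1Cc2c(Br)ccc(Br)c2N1C(=O)OC(C)(C)C
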